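If G and J in the birch run are added up at each reading, the sum falls short of the charge, and I built my reckoning on that shortfall.

| setting | birch | green | violet | blue | amber |
|---|---|---|---|---|---|
| G | 0.22 M | 0.050 M | 0.20 M | 0.20 M | 0.30 M |
| E | 10 mol% | 20 mol% | 10 mol% | 3 mol% | 30 mol% |
| remark | run made earlier |  |  |  |  |
| time |  | 2.0 h | 2.0 h | 2.0 h | 2.0 h |

birch run (percent of the G charged)

| time / min | J / % | G / % |
|---|---|---|
| 6.00 | 2.9 | 93.2 |
| 12.0 | 8.0 | 87.8 |
| 30.0 | 20.7 | 74.9 |
| 80.0 | 44.3 | 49.6 |

(scatter of a reading: 0.5 percentage points)

- the flasks put in order of amount of J, in percent of the G charged, best first, at 2.0 h (green / violet / blue / amber)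
- the same order at 15 h (green / violet / blue / amber)
- the amount of J, in percent of the G charged of the flask you put first, at 2.0 h
- the amount of J, in percent of the G charged of the flask you put last, at 2.0 h

- no earlier run changes the charge of E; that part of a forecast is a guess

In the first instants of birch, by 6.00 min, 3.9 percentage points of the charge was already missing. If each missing G sat on one E, that was 39.0% of the E charged, so I took it for G quickly bound to the catalyst, which also fits the lag in J.

In the middle of birch the shortfall crept from 4.2 points at 12.0 min to 6.1 points at 80.0 min, while J rose by 36 points. Their quotient, 0.0523, is my loss ratio, the points of charge lost for good per point of J made, a kind of selectivity factor. It is a reading, and a rough one, since the creep is not many times the scatter of 0.5 points.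

I guessed that the loss competes with turnover and needs G, so I scaled the ratio with the G charged. At 2.0 h I expected pace to rule, and I ranked the flasks by E per litre, another guess: amber 0.0900 M, violet 0.0200 M, green 0.0100 M, blue 0.00600 M.

Towards the end, a flask that finishes should stop at its charge minus its loss. That gave amber 92.9%, violet 95.2% and green 98.8%, so at 15 h I put green above violet above amber. Blue held less E per litre than any other flask, so I left it last at 15 h as well.

The forecast gave amber > violet > green > blue at 2.0 h, with 88% and 17% at the two ends, and amber > violet > green > blue at 15 h, which differs from my order there: “At 15 h the order should stay the same, limited by catalyst lifetime.”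

The flasks gave amber > violet > green > blue at 2.0 h, with amber 90.1% and blue 19.6%, and green > violet > amber > blue at 15 h, with green 97.4%, violet 93.1%, amber 91.0% and blue 49.6%.

    G + E ⇌ D (K = 3.10 M⁻¹, k = 0.930 M⁻¹ min⁻¹)
    D ⇌ L (K = 1.90, k = 0.670 min⁻¹)
    L → E + J (k = 0.950 min⁻¹)
    G + L → Q (k = 0.360 M⁻¹ min⁻¹)

Amber held 15.0% of its catalyst as Q at 20.0 h, and its J of 91.0% then lay under the 92.9% that the loss ratio had allowed. A neighbour flask with amber's loading but 0.075 M of G brings the ratio's loss down to 1.78% of the charge, and at 2.00 h that flask held J 72.7%, G 23.9% and Q 4.13% of its catalyst.

All runs stem from a simulated flask for substances that don't exist.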